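## Retrosynthetic overview

1. The C14 aldehyde comes from a C14 methyl group by late allylic oxidation; the C15 acetate comes from a silyl ether.
2. The ten-membered ring is formed last, by ring-closing metathesis at C1=C10; the ring size enforces the cis olefin.
3. The C8 ester is installed with inversion (Mitsunobu) after a C7–C8 Barbier union of a 3-(bromomethyl)butenolide with 3-methylbut-3-enal, which also creates the exocyclic methylene and C7.
4. The butenolide ring is formed first, by carbonylative lactonization of a Z-iodoallylic alcohol made by asymmetric alkynylation of an E-enal (sets C6).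
5. The E-enal (C1–C6 and C15) comes from 4-methoxybenzyl alcohol by Birch dearomatization and Baeyer–Villiger ring expansion; the benzene ring is the template that fixes the C4=C5 geometry.

Assumption: the target is the (6R,7R,8R,2'S) isomer as encoded in the SMILES; positions use germacrane numbering (lactone O on C6, carbonyl C12, ester on C8, CHO = C14, CH2OAc = C15). TBDPS = tert-butyldiphenylsilyl, TBS = tert-butyldimethylsilyl.

## Route

Step 1 (key step)
Reactants: 1 4-methoxybenzyl alcohol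
Product: 3 4-(hydroxymethyl)cyclohex-3-en-1-one, via Birch diene 2 (not isolated)
Conditions: Li, NH3(l), THF, t-BuOH, −78 °C; NH4Cl; then (CO2H)2, THF/H2O, rt
Reagents that add atoms: water, O
Why: Birch reduction of the lithium alkoxide (which suppresses benzylic C–O hydrogenolysis) breaks the aromaticity to the 2,5-dihydroanisole, and mild oxalic acid hydrolysis of the enol ether gives the β,γ-enone without conjugation, so the ring now holds C1–C6 with the C4=C5 olefin locked cis.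

Step 2
Reactants: 3 4-(hydroxymethyl)cyclohex-3-en-1-one
Product: 4 4-[(TBDPS-oxy)methyl]cyclohex-3-en-1-one
Conditions: TBDPSCl, imidazole, DMF, rt
Reagents that add atoms: tert-butyl(chloro)diphenylsilane, CC(C)(C)[Si](Cl)(c1ccccc1)c1ccccc1
Why: Standard silylation of the primary alcohol gives an ether that survives the hydride, organozinc and acid steps ahead.

Step 3
Reactants: 4 4-[(TBDPS-oxy)methyl]cyclohex-3-en-1-one
Product: 5 5-[(TBDPS-oxy)methyl]-4,7-dihydrooxepin-2(3H)-one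
Conditions: Me3SiOOSiMe3, Me3SiOTf (10 mol %), CH2Cl2, −78 → −30 °C
Reagents that add atoms: bis(trimethylsilyl) peroxide, C[Si](C)(C)OO[Si](C)(C)C
Why: Baeyer–Villiger oxidation with the silyl peroxide attacks the ketone and not the trisubstituted olefin, and the allylic CH2 migrates in preference to the plain CH2, giving the seven-membered allylic lactone in which C3 and C6 are necessarily cis.

Step 4
Reactants: 5 5-[(TBDPS-oxy)methyl]-4,7-dihydrooxepin-2(3H)-one
Product: 7 (2E)-3-[(TBDPS-oxy)methyl]hepta-2,6-dien-1-ol, via lactol 6 (not isolated)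
Conditions: i-Bu2AlH (1.05 equiv), CH2Cl2, −78 °C; then Ph3P=CH2 (from Ph3PCH3Br, KN(SiMe3)2), THF, −78 °C → rt
Reagents that add atoms: methyltriphenylphosphonium bromide, C[P+](c1ccccc1)(c1ccccc1)c1ccccc1.[Br-]
Why: Partial reduction stops at the aluminium lactolate at −78 °C, and one-pot Wittig methylenation of the released aldehyde unveils the C6 allylic alcohol and the C1 vinyl group with the olefin geometry untouched.

Step 5
Reactants: 7 (2E)-3-[(TBDPS-oxy)methyl]hepta-2,6-dien-1-ol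
Product: 8 (2E)-3-[(TBDPS-oxy)methyl]hepta-2,6-dienal
Conditions: MnO2, CH2Cl2, rt
Reagents that add atoms: none
Why: Chemoselective allylic oxidation with MnO2 under neutral conditions gives the enal (CHO cis to the butenyl chain) without Z/E scrambling.

Step 6
Reactants: 8 (2E)-3-[(TBDPS-oxy)methyl]hepta-2,6-dienal; 9 tert-butyldimethyl(prop-2-yn-1-yloxy)silane
Product: 11 (4R,5E)-1-(TBS-oxy)-6-[(TBDPS-oxy)methyl]deca-5,9-dien-2-yn-4-ol, via alkynylzinc 10 (not isolated)
Conditions: (S,S)-ProPhenol (10 mol %), Ph3P=O (20 mol %), Me2Zn (3 equiv), toluene, 4 °C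
Reagents that add atoms: none
Why: Zinc–ProPhenol catalysed asymmetric alkynylation of the enal (Trost) delivers the alkynylzinc to one face of the aldehyde and sets C6 as R; the ligand hand is assigned by analogy and the (R,R) ligand is used if Mosher analysis shows the opposite sense.

Step 7
Reactants: 11 (4R,5E)-1-(TBS-oxy)-6-[(TBDPS-oxy)methyl]deca-5,9-dien-2-yn-4-ol
Product: 13 (2Z,4R,5E)-1-(TBS-oxy)-2-iodo-6-[(TBDPS-oxy)methyl]deca-2,5,9-trien-4-ol, via alkenylaluminate 12 (not isolated)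
Conditions: NaAlH2(OCH2CH2OCH3)2, THF, 0 °C; then I2, −78 °C
Reagents that add atoms: iodine, II
Why: Hydroxyl-directed trans-hydroalumination puts H on C7 and Al on C11 through a five-membered alkoxyaluminate, and iodinolysis with retention gives the Z vinyl iodide with iodine cis to C6.

Step 8
Reactants: 13 (2Z,4R,5E)-1-(TBS-oxy)-2-iodo-6-[(TBDPS-oxy)methyl]deca-2,5,9-trien-4-ol
Product: 14 (5R)-3-[(TBS-oxy)methyl]-5-{(1E)-2-[(TBDPS-oxy)methyl]hexa-1,5-dien-1-yl}furan-2(5H)-one
Conditions: PdCl2(PPh3)2 (3 mol %), CO (1 atm), K2CO3, THF, 35 °C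
Reagents that add atoms: carbon monoxide, [C-]#[O+]
Why: Palladium-catalysed carbonylative lactonization: the acylpalladium formed from the vinyl iodide is captured by the cis hydroxyl, closing the butenolide without touching C6.

Step 9
Reactants: 14 (5R)-3-[(TBS-oxy)methyl]-5-{(1E)-2-[(TBDPS-oxy)methyl]hexa-1,5-dien-1-yl}furan-2(5H)-one
Product: 15 (5R)-3-(bromomethyl)-5-{(1E)-2-[(TBDPS-oxy)methyl]hexa-1,5-dien-1-yl}furan-2(5H)-one
Conditions: Ph3PBr2, CH2Cl2, 0 °C → rt
Reagents that add atoms: dibromotriphenylphosphorane, BrP(Br)(c1ccccc1)(c1ccccc1)c1ccccc1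
Why: Direct silyl ether to bromide exchange with Ph3PBr2 converts the primary TBS ether into the allylic bromide while the bulkier, less basic TBDPS ether is left alone.

Step 10
Reactants: 16 3-methylbut-3-en-1-ol
Product: 17 3-methylbut-3-enal
Conditions: Dess–Martin periodinane, CH2Cl2, 0 °C; used at once as a solution
Reagents that add atoms: none
Why: Dess–Martin oxidation under neutral conditions gives the β,γ-unsaturated aldehyde without migration of the double bond into conjugation.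

Step 11
Reactants: 15 (5R)-3-(bromomethyl)-5-{(1E)-2-[(TBDPS-oxy)methyl]hexa-1,5-dien-1-yl}furan-2(5H)-one; 17 3-methylbut-3-enal
Product: 19 (4R,5R)-4-[(1S)-1-hydroxy-3-methylbut-3-en-1-yl]-3-methylidene-5-{(1E)-2-[(TBDPS-oxy)methyl]hexa-1,5-dien-1-yl}oxolan-2-one, via allylzinc bromide 18 (not isolated)
Conditions: Zn dust, THF/sat. aq NH4Cl, rt
Reagents that add atoms: none
Why: Zinc Barbier allylation: the allylzinc adds through its γ-carbon C7 (allyl transposition creates the exocyclic methylene) on the face opposite the C6 side chain, which sets 7R and the trans lactone, and the chair Zimmerman–Traxler transition state of the ring-locked allyl unit gives the 7,8-anti carbinol (8S).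

Step 12
Reactants: 19 (4R,5R)-4-[(1S)-1-hydroxy-3-methylbut-3-en-1-yl]-3-methylidene-5-{(1E)-2-[(TBDPS-oxy)methyl]hexa-1,5-dien-1-yl}oxolan-2-one; 20 (2S)-2-methylbutanoic acid
Product: 21 (1R)-3-methyl-1-[(2R,3R)-4-methylidene-5-oxo-2-{(1E)-2-[(TBDPS-oxy)methyl]hexa-1,5-dien-1-yl}oxolan-3-yl]but-3-en-1-yl (2S)-2-methylbutanoate
Conditions: PPh3, DIAD (premixed), toluene, 0 °C → rt
Reagents that add atoms: none
Why: Mitsunobu esterification displaces the activated C8 oxygen by the carboxylate with SN2 inversion, turning 8S into the required 8R ester in the same step that installs the side chain, whose own stereocentre is not touched.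

Step 13
Reactants: 21 (1R)-3-methyl-1-[(2R,3R)-4-methylidene-5-oxo-2-{(1E)-2-[(TBDPS-oxy)methyl]hexa-1,5-dien-1-yl}oxolan-3-yl]but-3-en-1-yl (2S)-2-methylbutanoate
Product: 22 (3aR,4R,6Z,10E,11aR)-10-[(TBDPS-oxy)methyl]-6-methyl-3-methylidene-2-oxo-2,3,3a,4,5,8,9,11a-octahydrocyclodeca[b]furan-4-yl (2S)-2-methylbutanoate
Conditions: second-generation Hoveyda–Grubbs catalyst (10 mol %), toluene (1 mM), 80 °C, argon sparge
Reagents that add atoms: none
Why: Ring-closing metathesis between the vinyl group and the 1,1-disubstituted olefin closes the ten-membered ring, whose size enforces the cis trisubstituted C1=C10 olefin; the exocyclic acrylate stays out because closure onto it would give a bridgehead olefin.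

Step 14
Reactants: 22 (3aR,4R,6Z,10E,11aR)-10-[(TBDPS-oxy)methyl]-6-methyl-3-methylidene-2-oxo-2,3,3a,4,5,8,9,11a-octahydrocyclodeca[b]furan-4-yl (2S)-2-methylbutanoate
Product: 24 (3aR,4R,6Z,10E,11aR)-10-(acetoxymethyl)-6-methyl-3-methylidene-2-oxo-2,3,3a,4,5,8,9,11a-octahydrocyclodeca[b]furan-4-yl (2S)-2-methylbutanoate, via primary alcohol 23 (not isolated)
Conditions: HF·pyridine, pyridine/THF, 0 °C → rt; then Ac2O, DMAP
Reagents that add atoms: acetic anhydride, CC(=O)OC(C)=O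
Why: Fluoride desilylation under non-basic conditions spares the α-methylene lactone, and DMAP-catalysed acetylation of the freed primary alcohol installs the C15 acetate.

Step 15
Reactants: 24 (3aR,4R,6Z,10E,11aR)-10-(acetoxymethyl)-6-methyl-3-methylidene-2-oxo-2,3,3a,4,5,8,9,11a-octahydrocyclodeca[b]furan-4-yl (2S)-2-methylbutanoate
Product: 26 (3aR,4R,6E,10E,11aR)-10-(acetoxymethyl)-6-formyl-3-methylidene-2-oxo-2,3,3a,4,5,8,9,11a-octahydrocyclodeca[b]furan-4-yl (2S)-2-methylbutanoate, via allylic alcohol 25 (not isolated)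
Conditions: SeO2 (0.5 equiv), t-BuOOH, CH2Cl2, rt; then MnO2
Reagents that add atoms: tert-butyl hydroperoxide, CC(C)(C)OO; selenium dioxide (oxygen carrier), O=[Se]=O
Why: Riley allylic oxidation (ene reaction then [2,3]-sigmatropic shift) hydroxylates the methyl group trans to C2 on the most electron-rich olefin with the ring-cis geometry kept, and MnO2 takes the allylic alcohol to the enal.

## Compound list

1 | 4-methoxybenzyl alcohol | COc1ccc(CO)cc1 | starting material
2 | (4-methoxycyclohexa-1,4-dien-1-yl)methanol | COC1=CCC(CO)=CC1 | intermediate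
3 | 4-(hydroxymethyl)cyclohex-3-en-1-one | O=C1CCC(CO)=CC1 | intermediate
4 | 4-[(TBDPS-oxy)methyl]cyclohex-3-en-1-one | O=C1CCC(CO[Si](c2ccccc2)(c2ccccc2)C(C)(C)C)=CC1 | intermediate
5 | 5-[(TBDPS-oxy)methyl]-4,7-dihydrooxepin-2(3H)-one | O=C1CCC(CO[Si](c2ccccc2)(c2ccccc2)C(C)(C)C)=CCO1 | intermediate
6 | 5-[(TBDPS-oxy)methyl]-2,3,4,7-tetrahydrooxepin-2-ol (lactol, present as its aluminium alkoxide) | OC1CCC(CO[Si](c2ccccc2)(c2ccccc2)C(C)(C)C)=CCO1 | intermediate
7 | (2E)-3-[(TBDPS-oxy)methyl]hepta-2,6-dien-1-ol (CH2OH cis to the butenyl chain) | C=CCC/C(CO[Si](c1ccccc1)(c1ccccc1)C(C)(C)C)=C\CO | intermediate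
8 | (2E)-3-[(TBDPS-oxy)methyl]hepta-2,6-dienal | C=CCC/C(CO[Si](c1ccccc1)(c1ccccc1)C(C)(C)C)=C\C=O | intermediate
9 | tert-butyldimethyl(prop-2-yn-1-yloxy)silane | C#CCO[Si](C)(C)C(C)(C)C | starting material
10 | methyl[3-(TBS-oxy)prop-1-yn-1-yl]zinc | C[Zn]C#CCO[Si](C)(C)C(C)(C)C | intermediate
11 | (4R,5E)-1-(TBS-oxy)-6-[(TBDPS-oxy)methyl]deca-5,9-dien-2-yn-4-ol | C=CCC/C(CO[Si](c1ccccc1)(c1ccccc1)C(C)(C)C)=C\[C@@H](O)C#CCO[Si](C)(C)C(C)(C)C | intermediate
12 | sodium (5R)-2,2-bis(2-methoxyethoxy)-3-[(TBS-oxy)methyl]-5-{(1E)-2-[(TBDPS-oxy)methyl]hexa-1,5-dien-1-yl}-2,5-dihydro-1,2-oxaluminol-2-uide | C=CCC/C(CO[Si](c1ccccc1)(c1ccccc1)C(C)(C)C)=C\[C@H]1O[Al-](OCCOC)(OCCOC)C(CO[Si](C)(C)C(C)(C)C)=C1.[Na+] | intermediate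
13 | (2Z,4R,5E)-1-(TBS-oxy)-2-iodo-6-[(TBDPS-oxy)methyl]deca-2,5,9-trien-4-ol | C=CCC/C(CO[Si](c1ccccc1)(c1ccccc1)C(C)(C)C)=C\[C@@H](O)/C=C(\I)CO[Si](C)(C)C(C)(C)C | intermediate
14 | (5R)-3-[(TBS-oxy)methyl]-5-{(1E)-2-[(TBDPS-oxy)methyl]hexa-1,5-dien-1-yl}furan-2(5H)-one | C=CCC/C(CO[Si](c1ccccc1)(c1ccccc1)C(C)(C)C)=C\[C@H]1OC(=O)C(CO[Si](C)(C)C(C)(C)C)=C1 | intermediate
15 | (5R)-3-(bromomethyl)-5-{(1E)-2-[(TBDPS-oxy)methyl]hexa-1,5-dien-1-yl}furan-2(5H)-one | C=CCC/C(CO[Si](c1ccccc1)(c1ccccc1)C(C)(C)C)=C\[C@H]1OC(=O)C(CBr)=C1 | intermediate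
16 | 3-methylbut-3-en-1-ol | CC(=C)CCO | starting material
17 | 3-methylbut-3-enal | CC(=C)CC=O | intermediate
18 | bromo{[(5R)-2-oxo-5-{(1E)-2-[(TBDPS-oxy)methyl]hexa-1,5-dien-1-yl}-2,5-dihydrofuran-3-yl]methyl}zinc | C=CCC/C(CO[Si](c1ccccc1)(c1ccccc1)C(C)(C)C)=C\[C@H]1OC(=O)C(C[Zn]Br)=C1 | intermediate
19 | (4R,5R)-4-[(1S)-1-hydroxy-3-methylbut-3-en-1-yl]-3-methylidene-5-{(1E)-2-[(TBDPS-oxy)methyl]hexa-1,5-dien-1-yl}oxolan-2-one | C=C1C(=O)O[C@H](/C=C(/CO[Si](c2ccccc2)(c2ccccc2)C(C)(C)C)CCC=C)[C@H]1[C@@H](O)CC(C)=C | intermediate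
20 | (2S)-2-methylbutanoic acid | CC[C@H](C)C(=O)O | starting material
21 | (1R)-3-methyl-1-[(2R,3R)-4-methylidene-5-oxo-2-{(1E)-2-[(TBDPS-oxy)methyl]hexa-1,5-dien-1-yl}oxolan-3-yl]but-3-en-1-yl (2S)-2-methylbutanoate | C=C1C(=O)O[C@H](/C=C(/CO[Si](c2ccccc2)(c2ccccc2)C(C)(C)C)CCC=C)[C@H]1[C@@H](CC(C)=C)OC(=O)[C@@H](C)CC | intermediate
22 | (3aR,4R,6Z,10E,11aR)-10-[(TBDPS-oxy)methyl]-6-methyl-3-methylidene-2-oxo-2,3,3a,4,5,8,9,11a-octahydrocyclodeca[b]furan-4-yl (2S)-2-methylbutanoate (both ring olefins cis) | C=C1C(=O)O[C@@H]2/C=C(/CO[Si](c3ccccc3)(c3ccccc3)C(C)(C)C)CC/C=C(/C)C[C@@H](OC(=O)[C@@H](C)CC)[C@@H]12 | intermediate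
23 | (3aR,4R,6Z,10E,11aR)-10-(hydroxymethyl)-6-methyl-3-methylidene-2-oxo-2,3,3a,4,5,8,9,11a-octahydrocyclodeca[b]furan-4-yl (2S)-2-methylbutanoate | C=C1C(=O)O[C@@H]2/C=C(/CO)CC/C=C(/C)C[C@@H](OC(=O)[C@@H](C)CC)[C@@H]12 | intermediate
24 | (3aR,4R,6Z,10E,11aR)-10-(acetoxymethyl)-6-methyl-3-methylidene-2-oxo-2,3,3a,4,5,8,9,11a-octahydrocyclodeca[b]furan-4-yl (2S)-2-methylbutanoate | C=C1C(=O)O[C@@H]2/C=C(/COC(C)=O)CC/C=C(/C)C[C@@H](OC(=O)[C@@H](C)CC)[C@@H]12 | intermediate
25 | (3aR,4R,6E,10E,11aR)-10-(acetoxymethyl)-6-(hydroxymethyl)-3-methylidene-2-oxo-2,3,3a,4,5,8,9,11a-octahydrocyclodeca[b]furan-4-yl (2S)-2-methylbutanoate | C=C1C(=O)O[C@@H]2/C=C(/COC(C)=O)CC/C=C(/CO)C[C@@H](OC(=O)[C@@H](C)CC)[C@@H]12 | intermediate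
26 | (3aR,4R,6E,10E,11aR)-10-(acetoxymethyl)-6-formyl-3-methylidene-2-oxo-2,3,3a,4,5,8,9,11a-octahydrocyclodeca[b]furan-4-yl (2S)-2-methylbutanoate | C=C1C(=O)O[C@@H]2/C=C(/COC(C)=O)CC/C=C(/C=O)C[C@@H](OC(=O)[C@@H](C)CC)[C@@H]12 | target

## Step count and risks

Total steps: 15. Longest linear sequence: 14 (steps 1–9 and 11–15; step 10 is the only side step).

The three steps most likely to fail:

Step 12 (Mitsunobu inversion at a hindered carbinol next to the lactone; it also depends on the Barbier giving the 8S alcohol). The fallback sets out from 15 and makes the C7–C8 bond through an open transition state instead. Palladium-catalysed stannylation of 15 with hexabutylditin gives the allylstannane F1. Its BF3·OEt2-promoted addition to 17, again anti to the C6 side chain, runs through an antiperiplanar open transition state that is syn-selective and gives the 8R alcohol F2. Esterification of F2 with 20 under DCC/DMAP with retention comes back to the route at 21.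

Step 13 (ring-closing metathesis to a trisubstituted olefin in a ten-membered ring, with an acrylate-type olefin present). The fallback sets out from 21 and masks the α-methylene lactone. Conjugate addition of dimethylamine gives the amine adduct F3 (C11 epimers). Metathesis of its camphorsulfonate salt gives the macrocyclic amine F4. Quaternization with MeI gives the methiodide F5, and NaHCO3-induced elimination restores the exocyclic methylene and comes back at 22.

Step 15 (site selectivity of the SeO2 oxidation among several allylic positions). The fallback sets out from 24 and moves the oxygen in by stages. Epoxidation of the electron-rich C1=C10 olefin with mCPBA gives the epoxide F6. Isomerization with Me3SiOTf/2,6-lutidine and mild acid work-up gives the exo-methylene allylic alcohol F7 (OH on C1). SOCl2 converts it with allylic transposition into the primary allylic chloride F8, the ring again favouring the cis olefin. Oxidation with N-methylmorpholine N-oxide in DMSO gives the enal and comes back at 26.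

## Further compounds

F1 | step 12 | tributyl{[(5R)-2-oxo-5-{(1E)-2-[(TBDPS-oxy)methyl]hexa-1,5-dien-1-yl}-2,5-dihydrofuran-3-yl]methyl}stannane | C=CCC/C(CO[Si](c1ccccc1)(c1ccccc1)C(C)(C)C)=C\[C@H]1OC(=O)C(C[Sn](CCCC)(CCCC)CCCC)=C1
F2 | step 12 | (4R,5R)-4-[(1R)-1-hydroxy-3-methylbut-3-en-1-yl]-3-methylidene-5-{(1E)-2-[(TBDPS-oxy)methyl]hexa-1,5-dien-1-yl}oxolan-2-one | C=C1C(=O)O[C@H](/C=C(/CO[Si](c2ccccc2)(c2ccccc2)C(C)(C)C)CCC=C)[C@H]1[C@H](O)CC(C)=C
F3 | step 13 | dimethylamine adduct of 21 (4-[(dimethylamino)methyl]oxolanone, C11 epimers) | CN(C)CC1C(=O)O[C@H](/C=C(/CO[Si](c2ccccc2)(c2ccccc2)C(C)(C)C)CCC=C)[C@H]1[C@@H](CC(C)=C)OC(=O)[C@@H](C)CC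
F4 | step 13 | macrocyclic amine (22 with CH–CH2NMe2 in place of the exocyclic methylene) | CN(C)CC1C(=O)O[C@@H]2/C=C(/CO[Si](c3ccccc3)(c3ccccc3)C(C)(C)C)CC/C=C(/C)C[C@@H](OC(=O)[C@@H](C)CC)[C@@H]12
F5 | step 13 | trimethylammonium iodide of F4 | C[N+](C)(C)CC1C(=O)O[C@@H]2/C=C(/CO[Si](c3ccccc3)(c3ccccc3)C(C)(C)C)CC/C=C(/C)C[C@@H](OC(=O)[C@@H](C)CC)[C@@H]12.[I-]
F6 | step 15 | 1,10-epoxide of 24 (epoxide configuration not assigned) | C=C1C(=O)O[C@@H]2/C=C(/COC(C)=O)CCC3OC3(C)C[C@@H](OC(=O)[C@@H](C)CC)[C@@H]12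
F7 | step 15 | 1-hydroxy-10(14)-methylidene isomer of 24 (C1 configuration not assigned) | C=C1C(=O)O[C@@H]2/C=C(/COC(C)=O)CCC(O)C(=C)C[C@@H](OC(=O)[C@@H](C)CC)[C@@H]12
F8 | step 15 | 14-chloro derivative of 24 (ring-cis C1=C10) | C=C1C(=O)O[C@@H]2/C=C(/COC(C)=O)CC/C=C(/CCl)C[C@@H](OC(=O)[C@@H](C)CC)[C@@H]12
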